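In a one-step world every molecule of starting material that reacts ends as product, so a run that has used up its starting material stands at 100%. The earlier runs refuse that world: north-west stands at 80.6% and west at 59.7% at their last readings, so I compute just the missing share, as a correction to the whole.

| flask | starting material | coupling partner | base | protic impurity | temperature | remark | time |
|---|---|---|---|---|---|---|---|
| north-west | 0.50 mM | 2.5 equiv | 0.050 equiv | 0.10 mM | 30 °C | run made earlier |  |
| south-east | 0.50 mM | 2.5 equiv | 0.075 equiv | 0.10 mM | 41 °C | run made earlier |  |
| west | 0.50 mM | 2.5 equiv | 0.10 equiv | 0.20 mM | 30 °C | run made earlier |  |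
| birch | 0.50 mM | 2.50 equiv | 0.100 equiv | 0.100 mM | 25 °C |  | 3.0 min |
| larch | 0.50 mM | 2.50 equiv | 0.100 equiv | 0.100 mM | 45 °C |  | 3.0 min |

- north-west (time / min: product / %, starting material / %): 0.200: 12.9, 67.9; 0.500: 54.2, 24.7; 1.00: 79.6, 1.1; 1.50: 80.6, 1.1; 2.00: 80.1, 0.1; 3.00: 79.8, 0; 4.00: 80.6, 0
- south-east (time / s: product / %, starting material / %): 10.0: 18.1, 63.0; 15.0: 32.5, 47.8; 25.0: 59.8, 19.5; 40.0: 77.3, 3.4; 50.0: 77.8, 0.7; 80.0: 79.8, 0.5; 120: 80.3, 0
- west (time / min: product / %, starting material / %): 0.667: 34.2, 25.7; 1.33: 58.9, 1.9; 2.00: 60.3, 0.2; 3.00: 59.8, 0; 4.00: 59.7, 0

(standard deviation of a reading: 0.5 percentage points)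

- which flask leads in amount of product, in percent of the starting material charged ("all alike" within 1.5 percentage points) (birch / larch / all alike)
- how much product is there at the end, in percent of the starting material charged: birch
- how much product is there at the end, in percent of the starting material charged: larch

For birch and larch, c(protic impurity)/c(starting material) is 20.0%. I call this share the impurity toll: the part of the charged starting material lost one to one to the protic impurity. It leaves a ceiling of 80.0% for product, with the starting material as limiting reagent against 2.50 equiv of coupling partner.

But a ratio of charges could fit by chance, so I hold it against the readings. West has a toll of 40.0%, and its first reading already lacks 40.1% of the charge. North-west lacks 19.2% at 0.200 min, with product at just 12.9%, so the toll is paid early.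

Might heat change it for larch? South-east, at 41 °C, lacks 18.9% at 10.0 s and ends at 80.3%, so I see no shift, though 45 °C lies beyond the runs.

Might birch, colder than any run, fall short of the ceiling in time? West, with base as in birch, is down to 1.9% starting material at 1.33 min, and birch has 3.0 min, an allowance of 2.26. From 30 °C to 41 °C, with base differing, the time to a few percent shrinks about 1.50-fold, so cooling to 25 °C should cost less than the allowance. I commit to the ceiling in both flasks.

The forecast gives 80% for birch, 80% for larch, and all alike: “The final yield tracks only the impurity.”

The simulation gives 80.0% for birch and 80.0% for larch, so the answer is all alike.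

    starting material + protic impurity → quenched substrate (k = 9560 L mol⁻¹ s⁻¹, Ea = 24.0 kJ mol⁻¹)
    starting material + coupling partner → product + by-product (k = 6.61 L mol⁻¹ s⁻¹, Ea = 44.0 kJ mol⁻¹)
    starting material + coupling partner + by-product → product + 2 by-product (k = 2.83 × 10⁵ L² mol⁻² s⁻¹, Ea = 12.0 kJ mol⁻¹)
    base + by-product ⇌ salt, settled at all times (K = 2.09 × 10⁷ L mol⁻¹, ΔH = −28.0 kJ mol⁻¹)
    (constants at 25 °C)

Product in birch stands at the ceiling, although 0.572% of starting material still remained at 1.50 min. At 3.00 min birch holds 0% starting material, and larch holds 0%. Ten times the time, 30.0 min, changes product by 1.8 × 10⁻⁴ percentage points in birch and by 0 points in larch, so both flasks have come to rest. The neighbour of birch with 1.00 equiv of coupling partner stands 13 points below the same ceiling at 3.00 min, with 12.6% of starting material still present.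

The earlier runs and the new flask are simulated from invented constants; the scatter is artificial.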